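The indole is cut across its pyrrole ring at C3–C3a and N1–C2. The feature exploited is the substitution of that ring, pyrimidine on C3 and only hydrogen on C2, together with the place of C3a in the benzene ring between C7a (attached to N1) and C4 (attached to oxygen). An aniline iodinated between its amino and methoxy groups maps directly onto this. One palladium heteroannulation of 5-bromo-2-iodo-3-methoxyaniline with a pyrimidinyl silyl alkyne should close the pyrrole ring with the 4-oxygen/6-bromo pattern already in place, silicon holding C2. The pyrimidine travels as its 2,4-dimethoxy form and is converted into the 4-amino-2-bromo ring afterwards.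

Key step: step 5

Remark: the target has no stereocentre. The hydrolysis in step 6 is assumed to run by addition of water to the N-protonated pyrimidine, so methanol is released. Compound 14 is drawn as the simple aryloxydibromoborane.

Step 1
Reactants: 1 2-methoxy-6-nitroaniline
Product: 2 4-bromo-2-methoxy-6-nitroaniline
Conditions: NBS (1.05 equiv), DMF, 0 °C → rt
Reagents that add atoms: N-bromosuccinimide, O=C1CCC(=O)N1Br
Why: Electrophilic aromatic bromination in which the amino group is the strongest donor and both of its ortho positions are occupied, so bromine should enter para to it, at a carbon that is also meta to the nitro group.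

Step 2
Reactants: 2 4-bromo-2-methoxy-6-nitroaniline
Product: 4 5-bromo-2-iodo-1-methoxy-3-nitrobenzene, via arenediazonium hydrogen sulfate 3 (not isolated)
Conditions: NaNO2, H2SO4, AcOH/H2O, 0–5 °C; then KI, H2O, 0 °C → rt
Reagents that add atoms: KI (potassium iodide), [K+].[I-]; NaNO2 (sodium nitrite), [Na+].[O-]N=O (its nitrogen stays only in 3); sulfuric acid, OS(=O)(=O)O (counter-ion of 3 only)
Why: Diazotisation of the weakly basic nitroaniline in strong acid followed by Sandmeyer-type iododediazoniation, in which iodide itself reduces the diazonium ion to the aryl radical, so no copper salt is needed and the bromide, ether and nitro group stay untouched.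

Step 3
Reactants: 4 5-bromo-2-iodo-1-methoxy-3-nitrobenzene
Product: 5 5-bromo-2-iodo-3-methoxyaniline
Conditions: Fe powder, NH4Cl, EtOH/H2O, 80 °C
Reagents that add atoms: none
Why: Béchamp-type reduction of the nitro group by iron under near-neutral conditions, which should leave the aryl iodide and aryl bromide intact where catalytic hydrogenation would not.

Step 4
Reactants: 6 5-iodo-2,4-dimethoxypyrimidine; 7 trimethylsilylacetylene
Product: 8 2,4-dimethoxy-5-[(trimethylsilyl)ethynyl]pyrimidine
Conditions: PdCl2(PPh3)2 (2 mol %), CuI (4 mol %), Et3N, THF, rt → 45 °C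
Reagents that add atoms: none
Why: Sonogashira coupling of a heteroaryl iodide with a terminal alkyne, in which the C–Si bond tolerates triethylamine and the two methoxy groups keep the pyrimidine inert towards the amine.

Step 5
Reactants: 5 5-bromo-2-iodo-3-methoxyaniline; 8 2,4-dimethoxy-5-[(trimethylsilyl)ethynyl]pyrimidine (1.5 equiv)
Product: 9 6-bromo-3-(2,4-dimethoxypyrimidin-5-yl)-4-methoxy-2-(trimethylsilyl)-1H-indole
Conditions: Pd(OAc)2 (10 mol %), LiCl (1 equiv), Na2CO3 (3 equiv), DMF, 100 °C
Reagents that add atoms: none
Why: Zerovalent palladium formed in situ from Pd(OAc)2 inserts into the C–I bond of 5, alkyne 8 then undergoes syn-carbopalladation that delivers the aryl carbon to the pyrimidinyl-bearing alkyne carbon (new C3–C3a bond) and palladium to the silyl-bearing carbon, and after the aniline nitrogen replaces halide on palladium, C–N reductive elimination forms N1–C2. The closest known reaction type is the Larock heteroannulation of 2-iodoanilines with silyl-substituted internal alkynes. The five-membered pyrrole ring is closed by reductive elimination from a six-membered azapalladacycle, a formal [3+2] annulation in which C3a, C7a and N1 come from the aniline and C2 and C3 from the alkyne. No stereocentre is formed. Two selectivities are needed: the regiochemistry, secured by the bulk of the trimethylsilyl group, which stays next to palladium during insertion and so ends on C2, and insertion into C–I in preference to C–Br, secured by the much weaker C–I bond under phosphine-free conditions.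

Step 6
Reactants: 9 6-bromo-3-(2,4-dimethoxypyrimidin-5-yl)-4-methoxy-2-(trimethylsilyl)-1H-indole
Product: 11 5-(6-bromo-4-methoxy-1H-indol-3-yl)pyrimidine-2,4(1H,3H)-dione, via 2-unsubstituted dimethoxypyrimidinyl indole 10 (not isolated)
Conditions: 6 M HCl (aq), 1,4-dioxane, 90 °C
Reagents that add atoms: water, O
Why: Acid-mediated ipso-protodesilylation at the electron-rich indole C2 followed by hydrolysis of the two imidate-type methoxy groups of the N-protonated pyrimidine (addition of water at C2 and C4, loss of methanol), while the aryl methyl ether and the aryl bromide are inert to aqueous HCl.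

Step 7
Reactants: 11 5-(6-bromo-4-methoxy-1H-indol-3-yl)pyrimidine-2,4(1H,3H)-dione
Product: 12 6-bromo-3-(2,4-dibromopyrimidin-5-yl)-4-methoxy-1H-indole
Conditions: POBr3 (4 equiv), PhNMe2 (1 equiv), toluene, 100 °C
Reagents that add atoms: phosphoryl bromide, O=P(Br)(Br)Br
Why: Deoxybromination of both lactam carbonyls (O-phosphorylation, then addition–elimination by bromide), the standard conversion of uracils into 2,4-dihalopyrimidines, with the amine buffering HBr so that the indole and the methyl ether should survive.

Step 8
Reactants: 12 6-bromo-3-(2,4-dibromopyrimidin-5-yl)-4-methoxy-1H-indole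
Product: 13 2-bromo-5-(6-bromo-4-methoxy-1H-indol-3-yl)pyrimidin-4-amine
Conditions: NH3 (0.5 M in 1,4-dioxane, excess), sealed tube, rt → 50 °C
Reagents that add atoms: ammonia, N
Why: Nucleophilic aromatic substitution, which in 2,4-dihalopyrimidines favours C4 (larger LUMO coefficient, para-quinoid Meisenheimer adduct) and is self-limiting because the new amino group deactivates C2, while the phenol is still a methyl ether and so cannot attack C4 intramolecularly and the indole C6–Br is not activated.

Step 9
Reactants: 13 2-bromo-5-(6-bromo-4-methoxy-1H-indol-3-yl)pyrimidin-4-amine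
Product: 15 3-(4-amino-2-bromopyrimidin-5-yl)-6-bromo-1H-indol-4-ol, via aryloxydibromoborane 14 (not isolated)
Conditions: BBr3 (6 equiv), CH2Cl2, −78 °C → rt; then H2O, 0 °C
Reagents that add atoms: boron tribromide, BrB(Br)Br (its boron and bromine stay only in 14)
Why: Lewis acid ether cleavage in which BBr3 binds the ether oxygen and bromide attacks the methyl group, the excess covering coordination to the nitrogen atoms, and because the reagent carries only bromide no halogen scrambling at pyrimidine C2 can occur before water hydrolyses the O–B bond.

Compound list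
1 | 2-methoxy-6-nitroaniline | COc1cccc([N+](=O)[O-])c1N | starting material
2 | 4-bromo-2-methoxy-6-nitroaniline | COc1cc(Br)cc([N+](=O)[O-])c1N | intermediate
3 | 4-bromo-2-methoxy-6-nitrobenzenediazonium hydrogen sulfate | COc1cc(Br)cc([N+](=O)[O-])c1[N+]#N.OS(=O)(=O)[O-] | intermediate
4 | 5-bromo-2-iodo-1-methoxy-3-nitrobenzene | COc1cc(Br)cc([N+](=O)[O-])c1I | intermediate
5 | 5-bromo-2-iodo-3-methoxyaniline | COc1cc(Br)cc(N)c1I | intermediate
6 | 5-iodo-2,4-dimethoxypyrimidine | COc1ncc(I)c(OC)n1 | starting material
7 | trimethylsilylacetylene | C#C[Si](C)(C)C | starting material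
8 | 2,4-dimethoxy-5-[(trimethylsilyl)ethynyl]pyrimidine | COc1ncc(C#C[Si](C)(C)C)c(OC)n1 | intermediate
9 | 6-bromo-3-(2,4-dimethoxypyrimidin-5-yl)-4-methoxy-2-(trimethylsilyl)-1H-indole | COc1ncc(-c2c([Si](C)(C)C)[nH]c3cc(Br)cc(OC)c23)c(OC)n1 | intermediate
10 | 6-bromo-3-(2,4-dimethoxypyrimidin-5-yl)-4-methoxy-1H-indole | COc1ncc(-c2c[nH]c3cc(Br)cc(OC)c23)c(OC)n1 | intermediate
11 | 5-(6-bromo-4-methoxy-1H-indol-3-yl)pyrimidine-2,4(1H,3H)-dione | COc1cc(Br)cc2[nH]cc(-c3c[nH]c(=O)[nH]c3=O)c12 | intermediate
12 | 6-bromo-3-(2,4-dibromopyrimidin-5-yl)-4-methoxy-1H-indole | COc1cc(Br)cc2[nH]cc(-c3cnc(Br)nc3Br)c12 | intermediate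
13 | 2-bromo-5-(6-bromo-4-methoxy-1H-indol-3-yl)pyrimidin-4-amine | COc1cc(Br)cc2[nH]cc(-c3cnc(Br)nc3N)c12 | intermediate
14 | dibromo{[3-(4-amino-2-bromopyrimidin-5-yl)-6-bromo-1H-indol-4-yl]oxy}borane | Nc1nc(Br)ncc1-c1c[nH]c2cc(Br)cc(OB(Br)Br)c12 | intermediate
15 | 3-(4-amino-2-bromopyrimidin-5-yl)-6-bromo-1H-indol-4-ol | Nc1nc(Br)ncc1-c1c[nH]c2cc(Br)cc(O)c12 | target

Total step count: 9
Longest linear sequence: 8 steps (steps 1, 2, 3, 5, 6, 7, 8 and 9, from 1 to 15)

Steps most likely to fail

Step 5. The arylpalladium species is flanked by the amino and methoxy groups and may insert the bulky silyl alkyne too slowly. Hydrodeiodination, insertion of palladium into C–Br, or base-induced loss of silicon from the alkyne with erosion of regiocontrol could then take over. The fallback sets out from 5 and closes the pyrrole ring by aminopalladation of a preformed aryl alkyne instead of by carbopalladation. Sonogashira coupling of 5 with 7 (PdCl2(PPh3)2, CuI, Et3N, rt) should give 5-bromo-3-methoxy-2-[(trimethylsilyl)ethynyl]aniline F1. Trifluoroacetic anhydride and pyridine in CH2Cl2 at 0 °C should convert it into N-{5-bromo-3-methoxy-2-[(trimethylsilyl)ethynyl]phenyl}-2,2,2-trifluoroacetamide F2. A Cacchi-type cyclisation of F2 with iodopyrimidine 6 (Pd(PPh3)4, K2CO3, MeCN, 80 °C) then follows. Oxidative addition takes place at the unhindered pyrimidinyl iodide, the amide nitrogen adds anti across the palladium-bound alkyne (5-endo-dig), reductive elimination forms the C3–pyrimidine bond, and the trifluoroacetyl group is lost under the carbonate conditions. The regiochemistry is fixed by the preformed aryl–alkyne bond, and the route is rejoined at 9.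

Step 7. The electron-rich NH-indole may break down, or the methyl ether may be cleaved by HBr, in hot POBr3, and the second oxygen may exchange incompletely. The fallback sets out from 11. The liquid and better-behaved POCl3 with PhNEt2 at 90 °C should give 6-bromo-3-(2,4-dichloropyrimidin-5-yl)-4-methoxy-1H-indole F3. Silyl-mediated halogen exchange with Me3SiBr in propionitrile at 80–100 °C then replaces both activated chlorides (at the 2- and 4-positions, through the N-silylpyrimidinium ion) by bromide. The route is rejoined at 12.

Step 8. Ammonia may attack C2 in competition with C4, since the twisted 4-methoxyindolyl group shields C4, or a second substitution may occur. The fallback sets out from 12. NaN3 (1.05 equiv) in DMF at 0 °C is a small, linear and more discriminating nucleophile and should give 3-(4-azido-2-bromopyrimidin-5-yl)-6-bromo-4-methoxy-1H-indole F4. Staudinger reduction (PPh3, THF/H2O, rt → 50 °C) then delivers the amine under neutral conditions that leave both C–Br bonds alone. The route is rejoined at 13.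

Further compounds
F1 | step 5 | 5-bromo-3-methoxy-2-[(trimethylsilyl)ethynyl]aniline | COc1cc(Br)cc(N)c1C#C[Si](C)(C)C
F2 | step 5 | N-{5-bromo-3-methoxy-2-[(trimethylsilyl)ethynyl]phenyl}-2,2,2-trifluoroacetamide | COc1cc(Br)cc(NC(=O)C(F)(F)F)c1C#C[Si](C)(C)C
F3 | step 7 | 6-bromo-3-(2,4-dichloropyrimidin-5-yl)-4-methoxy-1H-indole | COc1cc(Br)cc2[nH]cc(-c3cnc(Cl)nc3Cl)c12
F4 | step 8 | 3-(4-azido-2-bromopyrimidin-5-yl)-6-bromo-4-methoxy-1H-indole | COc1cc(Br)cc2[nH]cc(-c3cnc(Br)nc3N=[N+]=[N-])c12
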